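**Plan**

- Retrosynthesis: coelenterazine is first taken back to its 5,8-dihydro-2H form. The ring bonds N7–C6 (imine) and N4–C8a (amidine) are cut next, and last the amide bonds C3–N4 and C8a–N1.
- Enabling feature: with the bicycle numbered N1, C2, C3(=O), N4, C5, C6, N7, C8, C8a, the imidazolone ring (N1–C2–C3–N4–C8a) and the pyrazine ring (N4–C5–C6–N7–C8–C8a) share only N4–C8a. N7/C8/C8a are N, Cα and C=O of phenylalanine, N1/C2/C3 those of tyrosine, and N4/C5/C6 a 4-hydroxyphenacylamine. The core is therefore a linear Phe–Tyr–aminoketone chain minus two H2O and one H2.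
- Forward: the chain is joined N→C (Phe–Tyr amide, then Tyr–aminoketone amide). In one flask the five-membered ring closes first (N4–C8a, with N7 still a carbamate), then the six-membered ring (N7–C6). A dehydrogenation ends the route.
- Stereochemistry: the target has no stereocentre. C8 and C2 come from L-Phe and L-Tyr, are carried as labile, nominally (S) centres and both become sp2 in the last step, so their epimerization costs nothing.

Key step: step 3

Remark on the chemistry: the target is achiral, so "single enantiomer" is read as the 7H-tautomer of the given SMILES. The cyclization precursor enters the key step as its N7-Boc derivative, and the Boc group is removed inside that step after the first ring has formed.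

**Step 1**
Reactants: 1 N-(tert-butoxycarbonyl)-L-phenylalanine N-hydroxysuccinimide ester (Boc-L-Phe-OSu); 2 L-tyrosine
Product: 3 N-(tert-butoxycarbonyl)-L-phenylalanyl-L-tyrosine (Boc-L-Phe-L-Tyr-OH)
Conditions: NaHCO3 (2.5 equiv), H2O/THF 1:1, rt; then 1 M HCl, 0 °C, to pH 2–3
Reagents that add atoms: none
Why: Aminolysis of an N-hydroxysuccinimide active ester by the tyrosine amino group under Schotten–Baumann-type bicarbonate conditions should be selective for nitrogen over the phenol at pH about 8, and a urethane-protected active ester does not form an azlactone, so both L-centres pass through unchanged.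

**Step 2**
Reactants: 3 Boc-L-Phe-L-Tyr-OH; 4 2-amino-1-(4-hydroxyphenyl)ethanone hydrochloride
Product: 5 Boc-L-phenylalanyl-L-tyrosine N-[2-(4-hydroxyphenyl)-2-oxoethyl]amide
Conditions: EDC·HCl (1.1 equiv), HOBt (1.1 equiv), DMF, 0 °C; then 4 and NMM (2.1 equiv, added slowly), 0 °C → rt
Reagents that add atoms: none
Why: In this carbodiimide/HOBt amide coupling the acid is pre-activated and the α-aminoketone is released from its salt only in the presence of the active ester, so N-acylation should outrun self-condensation to a dihydropyrazine, any phenyl ester formed at a phenol is itself an acyl donor that is funnelled to the amide, and epimerization at the tyrosine centre is harmless because that centre is destroyed in step 4.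

**Step 3**
Reactants: 5 Boc-L-phenylalanyl-L-tyrosine N-[2-(4-hydroxyphenyl)-2-oxoethyl]amide
Product: 9 (2S,8S)-8-benzyl-2-(4-hydroxybenzyl)-6-(4-hydroxyphenyl)-5,8-dihydroimidazo[1,2-a]pyrazin-3(2H)-one (dihydrocoelenterazine), via O-silylated peptidyl ketone 6 (not isolated), via O-silylated Boc-aminoalkyl imidazolone 7 (not isolated), via aminoalkyl imidazolone 8 (not isolated)
Conditions: BSA (8 equiv), TMSCl (0.2 equiv), MeCN, 80 °C, Ar; evaporate; 4 M HCl/dioxane, rt; evaporate; NaOAc (3 equiv), degassed EtOH, rt, Ar
Reagents that add atoms: none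
Why: Proposed new method: BSA silylates both phenols (6) and converts the two secondary amides into O-silyl imidates, the imidate nitrogen N4 adds to the silyl-activated phenylalanine carbonyl C8a and trimethylsilanol (taken up as hexamethyldisiloxane) leaves to give the N7-Boc imidazolone 7; HCl then removes Boc and the silyl ethers, and on buffering with NaOAc the amine N7 of 8 condenses with the aryl ketone C6 to the cyclic imine 9. The closest known reaction types are the silylative cyclodehydration of N-acyl amino amides to GFP-chromophore-type imidazolones (and of 2-acylaminobenzamides to quinazolinones) and the cyclocondensation of an amine with an α-amido ketone to a dihydropyrazine, neither shown on a saturated peptidyl ketone nor combined in one flask. The imidazolone ring closes 5-exo-trig (N4 onto C8a) and the dihydropyrazine ring 6-exo-trig (N7 onto C6), each followed by loss of water. No stereocentre is created; C2 and C8 keep the L-derived configuration only nominally, both being acidic and both removed in step 4. The step needs N4→C8a to win over diketopiperazine-type attack of N7 on C3, over intermolecular imine formation and over closure of N1 or of the amide oxygen onto the ketone (six-membered enamide, Robinson–Gabriel oxazole): N7 stays a carbamate and then an ammonium ion until the imidazolone exists, the only weakly Lewis-acidic silylating medium leaves the ketone unactivated, and once ring one is formed N7 cannot reach C3 without a bridgehead amidine, so the 1,6-related ketone is its only partner.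

**Step 4**
Reactants: 9 (2S,8S)-8-benzyl-2-(4-hydroxybenzyl)-6-(4-hydroxyphenyl)-5,8-dihydroimidazo[1,2-a]pyrazin-3(2H)-one
Product: 10 coelenterazine, 8-benzyl-2-(4-hydroxybenzyl)-6-(4-hydroxyphenyl)imidazo[1,2-a]pyrazin-3(7H)-one
Conditions: chloranil (1.0 equiv), AcOH (cat.), degassed EtOH/CH2Cl2, 0 °C → rt, Ar
Reagents that add atoms: none
Why: In this quinone dehydrogenation (aromatization of a dihydropyrazine) acid-catalysed prototropy should give an electron-rich N–H dihydro tautomer that passes hydride to chloranil, after which the 7H-imidazopyrazinone tautomer results with C2 and C8 both sp2, and one equivalent of the mild quinone under argon in weakly acidic medium should limit over-oxidation of the oxygen-sensitive product.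

**Compound list**

1 | N-(tert-butoxycarbonyl)-L-phenylalanine N-hydroxysuccinimide ester (Boc-L-Phe-OSu) | CC(C)(C)OC(=O)N[C@@H](Cc1ccccc1)C(=O)ON1C(=O)CCC1=O | starting material
2 | L-tyrosine | N[C@@H](Cc1ccc(O)cc1)C(=O)O | starting material
3 | N-(tert-butoxycarbonyl)-L-phenylalanyl-L-tyrosine | CC(C)(C)OC(=O)N[C@@H](Cc1ccccc1)C(=O)N[C@@H](Cc1ccc(O)cc1)C(=O)O | intermediate
4 | 2-amino-1-(4-hydroxyphenyl)ethanone hydrochloride | Cl.NCC(=O)c1ccc(O)cc1 | starting material
5 | Boc-L-phenylalanyl-L-tyrosine N-[2-(4-hydroxyphenyl)-2-oxoethyl]amide (N7-Boc form of the cyclization precursor) | CC(C)(C)OC(=O)N[C@@H](Cc1ccccc1)C(=O)N[C@@H](Cc1ccc(O)cc1)C(=O)NCC(=O)c1ccc(O)cc1 | intermediate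
6 | bis(O-trimethylsilyl) ether of 5 (both phenols silylated; amides in equilibrium with their O-silyl imidates) | CC(C)(C)OC(=O)N[C@@H](Cc1ccccc1)C(=O)N[C@@H](Cc1ccc(O[Si](C)(C)C)cc1)C(=O)NCC(=O)c1ccc(O[Si](C)(C)C)cc1 | intermediate (not isolated)
7 | tert-butyl N-[(1S)-1-{(4S)-5-oxo-1-{2-oxo-2-[4-(trimethylsilyloxy)phenyl]ethyl}-4-[4-(trimethylsilyloxy)benzyl]-4,5-dihydro-1H-imidazol-2-yl}-2-phenylethyl]carbamate | CC(C)(C)OC(=O)N[C@@H](Cc1ccccc1)C1=N[C@@H](Cc2ccc(O[Si](C)(C)C)cc2)C(=O)N1CC(=O)c1ccc(O[Si](C)(C)C)cc1 | intermediate (not isolated)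
8 | (5S)-2-[(1S)-1-amino-2-phenylethyl]-5-(4-hydroxybenzyl)-3-[2-(4-hydroxyphenyl)-2-oxoethyl]-3,5-dihydro-4H-imidazol-4-one (formed as its hydrochloride, set free by NaOAc) | N[C@@H](Cc1ccccc1)C1=N[C@@H](Cc2ccc(O)cc2)C(=O)N1CC(=O)c1ccc(O)cc1 | intermediate (not isolated)
9 | (2S,8S)-8-benzyl-2-(4-hydroxybenzyl)-6-(4-hydroxyphenyl)-5,8-dihydroimidazo[1,2-a]pyrazin-3(2H)-one (dihydrocoelenterazine; both CH centres labile) | O=C1[C@H](Cc2ccc(O)cc2)N=C2[C@H](Cc3ccccc3)N=C(c3ccc(O)cc3)CN12 | intermediate
10 | coelenterazine, 8-benzyl-2-(4-hydroxybenzyl)-6-(4-hydroxyphenyl)imidazo[1,2-a]pyrazin-3(7H)-one (achiral) | O=c1c(Cc2ccc(O)cc2)nc2c(Cc3ccccc3)[nH]c(-c3ccc(O)cc3)cn1-2 | target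

**Step count**

Total steps: 4. Longest linear sequence: 4 steps (1 or 2 → 3 → 5 → 9 → 10).

**Steps most likely to fail**

1. Step 3 (new method). The silylated amide nitrogen may fail to add to the hindered C8a carbonyl, or closure onto the ketone may take over before the imidazolone has formed. The fallback closes the two rings in the opposite order with known reactions and sets out from 1 and 4.
   - Active-ester acylation (NaHCO3, THF/H2O, rt) should give tert-butyl N-[(2S)-1-{[2-(4-hydroxyphenyl)-2-oxoethyl]amino}-1-oxo-3-phenylpropan-2-yl]carbamate F1.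
   - Boc removal (4 M HCl/dioxane) and buffering (NaOAc, degassed EtOH, argon) let the amine condense with the α-amido ketone to (3S)-3-benzyl-5-(4-hydroxyphenyl)-3,6-dihydropyrazin-2(1H)-one F2, which already holds N7=C6.
   - Lawesson's reagent (THF, 50 °C) converts the lactam into (3S)-3-benzyl-5-(4-hydroxyphenyl)-3,6-dihydropyrazine-2(1H)-thione F3.
   - Condensation with commercial methyl L-tyrosinate (Hg(OAc)2, Et3N, THF; then cat. AcOH, toluene, 80 °C) forms the amidine N1–C8a, and ring nitrogen N4 then acylates itself with the ester (N4–C3). This is the thiolactam/amino ester route to fused imidazolones.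
   - The route is rejoined at 9, before step 4.

2. Step 4. The dehydrogenation may run on into over-oxidation or oxygenation of the electron-rich imidazopyrazinone as it forms. The fallback oxidizes at the level of an air-stable O-acyl derivative and sets out from 9.
   - Ac2O/pyridine (argon, 0 °C → rt) should trap the enol and both phenols as (8S)-8-benzyl-2-(4-acetoxybenzyl)-6-(4-acetoxyphenyl)-5,8-dihydroimidazo[1,2-a]pyrazin-3-yl acetate F4.
   - DDQ (1.05 equiv, dioxane, rt) aromatizes the dihydropyrazine ring to 8-benzyl-2-(4-acetoxybenzyl)-6-(4-acetoxyphenyl)imidazo[1,2-a]pyrazin-3-yl acetate F5, which no longer carries the oxidizable enol and can be purified in air.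
   - Acidic ethanolysis (HCl/EtOH, 50 °C, argon) removes the three acetyl groups and comes back at 10.

3. Step 2. The liberated α-aminoketone may self-condense (dihydropyrazine formation) faster than it is acylated, or acylation may be diverted to the phenols. The fallback uses the alcohol oxidation level and sets out from 3.
   - Coupling with commercial racemic octopamine hydrochloride (EDC·HCl, HOBt, NMM, DMF, 0 °C → rt), an amine that cannot self-condense, should give Boc-L-phenylalanyl-L-tyrosine N-[2-hydroxy-2-(4-hydroxyphenyl)ethyl]amide F6 (both carbinol epimers).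
   - DDQ (1.0 equiv, dioxane, rt) oxidizes the 4-hydroxybenzylic carbinol by way of its quinone methide, faster than the tyrosine CH2, and the route comes back at 5.

**Further compounds**

F1 | step 3 | tert-butyl N-[(2S)-1-{[2-(4-hydroxyphenyl)-2-oxoethyl]amino}-1-oxo-3-phenylpropan-2-yl]carbamate | CC(C)(C)OC(=O)N[C@@H](Cc1ccccc1)C(=O)NCC(=O)c1ccc(O)cc1
F2 | step 3 | (3S)-3-benzyl-5-(4-hydroxyphenyl)-3,6-dihydropyrazin-2(1H)-one | O=C1NCC(c2ccc(O)cc2)=N[C@H]1Cc1ccccc1
F3 | step 3 | (3S)-3-benzyl-5-(4-hydroxyphenyl)-3,6-dihydropyrazine-2(1H)-thione | S=C1NCC(c2ccc(O)cc2)=N[C@H]1Cc1ccccc1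
F4 | step 4 | (8S)-8-benzyl-2-(4-acetoxybenzyl)-6-(4-acetoxyphenyl)-5,8-dihydroimidazo[1,2-a]pyrazin-3-yl acetate | CC(=O)Oc1ccc(Cc2nc3[C@H](Cc4ccccc4)N=C(c4ccc(OC(C)=O)cc4)Cn3c2OC(C)=O)cc1
F5 | step 4 | 8-benzyl-2-(4-acetoxybenzyl)-6-(4-acetoxyphenyl)imidazo[1,2-a]pyrazin-3-yl acetate | CC(=O)Oc1ccc(Cc2nc3c(Cc4ccccc4)nc(-c4ccc(OC(C)=O)cc4)cn3c2OC(C)=O)cc1
F6 | step 2 | Boc-L-phenylalanyl-L-tyrosine N-[2-hydroxy-2-(4-hydroxyphenyl)ethyl]amide (carbinol epimers) | CC(C)(C)OC(=O)N[C@@H](Cc1ccccc1)C(=O)N[C@@H](Cc1ccc(O)cc1)C(=O)NCC(O)c1ccc(O)cc1
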